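What is there most of in each flask at the end, and how much of it?

common to all: starting material 1.5 M; capture agent 1.50 M; protic impurity 0.300 M

|  | time |
|---|---|
| violet | 25 min |
| green | 20 min |
| red | 15 min |

    starting material → open intermediate (k1 = 0.0139 min⁻¹)
    open intermediate ⇌ target (K2 = 1.14, k2 = 0.0519 min⁻¹)
    open intermediate ⇌ isomer of the product (K3 = 120, k3 = 0.0135 min⁻¹)
    open intermediate + capture agent → trapped intermediate (k4 = 0.251 M⁻¹ min⁻¹)
    starting material + protic impurity → quenched substrate (k5 = 0.142 M⁻¹ min⁻¹)
    starting material → decomposition product (k6 = 1.50 × 10⁻⁵ min⁻¹)

* which of these there is most of at the end, counted by the starting material in it, violet (starting material / target / trapped intermediate / open intermediate)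
* which of these there is most of at the end, counted by the starting material in it, green (starting material / target / trapped intermediate / open intermediate)
* which of these there is most of at the end, counted by the starting material in it, red (starting material / target / trapped intermediate / open intermediate)
* amount of the one of these that there is most of at the end, in percent of the starting material charged, violet
* amount of the one of these that there is most of at the end, in percent of the starting material charged, green
* amount of the one of these that there is most of at the end, in percent of the starting material charged, red

Two chemists dispute what the quench, the reaction of starting material with protic impurity, takes away. The first holds [protic impurity] near its charge of 0.300 M, so that the quench is pseudo-first-order and adds 0.0426 min⁻¹ to the opening step's 0.0139 min⁻¹. Violet then keeps 24.4% of its starting material, green 32.3% and red 42.8%. The second calls the impurity the limiting reagent: it takes 20.0% of the charge and stops, and the opening step works on the rest, which leaves violet 56.5%, green 60.6% and red 64.9%.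

My own reckoning goes round twice. With [starting material] at its charge, [protic impurity] falls by a factor e in 4.69 min. That is shorter than red's time, so I take the quench as working while [starting material] runs from 1.5 M down towards 1.20 M. Putting the mean, 1.35 M, back in gives 5.22 min. This lifetime, the time in which [protic impurity] falls by a factor e under the quench at that mean level, is what I carry. Even red's 15 min is 2.87 lifetimes, so I side with the second chemist, with a correction for the impurity still unused. I reckon 56.6% for violet, 60.9% for green and 65.9% for red. Run on the whole charge, the opening step passes 29.4% of it in violet, and less in the shorter flasks, so the leader is starting material in violet, starting material in green and starting material in red.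

The forecast takes the second side, with starting material at 55.8% in violet, 60.2% in green and 65.3% in red, saying of the other species that “none of these can overtake”.

The simulation gives starting material at 55.8% in violet, starting material at 60.2% in green and starting material at 65.4% in red, so the second chemist wins.

Violet stands 9.6 percentage points below red, 55.8% against 65.4%, and the difference in time is the main reason. The first chemist's view has its place in green at a time shorter than the lifetime: green at 4.00 min reads 84.1%, where that view gives 79.8% and the limiting-reagent view 75.7%. Green read at 80 min, after 15.3 lifetimes, reckons to 26.3% and stands at 25.7%.

(Its constants are assumed; what happens was integrated by code.)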